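**Plan**

- Retrosynthesis: the two methoxymethyl ethers (on O5 and O4′) are cut first. Then O1–C8a and C4–C4a are cut together, which opens ring C onto ring A and leaves an aryne (C4a≡C8a) and a β-oxy ester carrying O1, C2, C3 and C4.
- Enabling feature: C4a and C8a are neighbours on ring A, and O1 and C4 are 1,4-related through C2–C3. The C5 oxygen next to C4a polarises the aryne, so oxygen adds at C8a and the acyl carbon is captured at C4a.
- Ring A: 3-methoxyphenol is elaborated by three successive directed ortho-metalations (prenyl at C6, oxygen at C4a, silicon at C8a) to a 2-silylaryl triflate.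
- Chain: 4′-hydroxyacetophenone is homologated to a β-keto ester, reduced and O-silylated. Ring C then closes in the aryne annulation, and both acetals are removed last.
- Stereochemistry: the only stereocentre, C2 (S), is set by Ru-catalysed asymmetric transfer hydrogenation of the β-keto ester. It is carried through unchanged because its C–O bond is never broken.

Key step: step 11

Remark: flavanone numbering (O1, C2, C3, C4, C4a, C5 to C8, C8a; primed locants for the 2-aryl ring) is used for ring positions in all intermediates; prenyl = 3-methylbut-2-en-1-yl, MOM = methoxymethyl.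

**Route**

Step 1
Reactants: 1 3-methoxyphenol
Product: 2 1-methoxy-3-(methoxymethoxy)benzene
Conditions: MOMCl, iPr2NEt, CH2Cl2, 0 °C to rt
Reagents that add atoms: chloromethyl methyl ether COCCl
Why: O-alkylation of the phenol by the α-chloro ether (MOM protection) should be clean, and the acetal is the directing group for the next two metalations.

Step 2
Reactants: 2 1-methoxy-3-(methoxymethoxy)benzene
Product: 4 1-methoxy-3-(methoxymethoxy)-2-(3-methylbut-2-en-1-yl)benzene, via 2-lithio arene 3 (not isolated)
Conditions: n-BuLi, THF, 0 °C; then CuI (10 mol%), prenyl bromide, −78 °C to rt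
Reagents that add atoms: prenyl bromide CC(C)=CCBr
Why: Directed ortho-metalation removes the most acidic C–H, the one flanked by both oxygens, and the aryllithium (through a catalytic arylcopper) should undergo SN2 allylation at the primary carbon of prenyl bromide.

Step 3
Reactants: 4 1-methoxy-3-(methoxymethoxy)-2-(3-methylbut-2-en-1-yl)benzene
Product: 7 4-methoxy-2-(methoxymethoxy)-3-(3-methylbut-2-en-1-yl)phenol, via aryllithium 5 (not isolated), via dimethyl arylboronate 6 (not isolated)
Conditions: n-BuLi, TMEDA, THF, −20 to 0 °C; B(OMe)3, −78 °C to rt; then 30% H2O2, aq. NaOH, 0 °C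
Reagents that add atoms: hydrogen peroxide OO; trimethyl borate COB(OC)OC (boron is carried only by 6 and is lost on oxidation)
Why: In this second directed ortho-metalation the position between the oxygens is blocked, so the methoxymethoxy group (a stronger director than methoxy) should steer lithiation to its free ortho C–H (the future C4a), and borylation with alkaline peroxide oxidation (1,2-aryl shift from boron to oxygen) turns C–Li into C–OH without touching the trisubstituted alkene.

Step 4
Reactants: 7 4-methoxy-2-(methoxymethoxy)-3-(3-methylbut-2-en-1-yl)phenol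
Product: 8 4-methoxy-2-(methoxymethoxy)-3-(3-methylbut-2-en-1-yl)phenyl N-isopropylcarbamate
Conditions: iPrNCO, Et3N (cat.), CH2Cl2, rt
Reagents that add atoms: isopropyl isocyanate CC(C)N=C=O
Why: Base-catalysed addition of the phenol to the isocyanate gives the N-isopropyl carbamate, which is a strong ortho-director and can later be cleaved under mild base.

Step 5
Reactants: 8 4-methoxy-2-(methoxymethoxy)-3-(3-methylbut-2-en-1-yl)phenyl N-isopropylcarbamate
Product: 12 4-methoxy-2-(methoxymethoxy)-3-(3-methylbut-2-en-1-yl)-6-(trimethylsilyl)phenyl N-isopropylcarbamate, via N-silyl carbamate 9 (not isolated), via lithiated N-silyl carbamate 10 (not isolated), via C-silylated N-silyl carbamate 11 (not isolated)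
Conditions: TBSOTf, TMEDA, Et2O, 0 °C to rt; n-BuLi, TMEDA, −78 °C; TMSCl, −78 °C to rt; cold aq. NaHSO4 work-up
Reagents that add atoms: chlorotrimethylsilane C[Si](C)(C)Cl; tert-butyldimethylsilyl triflate CC(C)(C)[Si](C)(C)OS(=O)(=O)C(F)(F)F (its silyl group is carried only by 9 to 11)
Why: Carbamate-directed ortho-metalation after in situ N-silylation should be unambiguous, because the carbamate has only one free ortho C–H (the future C8a) and outranks the methoxy group as a director; the N–Si bond is hydrolysed on work-up.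

Step 6
Reactants: 12 4-methoxy-2-(methoxymethoxy)-3-(3-methylbut-2-en-1-yl)-6-(trimethylsilyl)phenyl N-isopropylcarbamate
Product: 14 4-methoxy-2-(methoxymethoxy)-3-(3-methylbut-2-en-1-yl)-6-(trimethylsilyl)phenyl trifluoromethanesulfonate, via 2-silylphenol 13 (not isolated)
Conditions: DBU, Et2NH, MeCN, 40 °C; then PhNTf2, rt
Reagents that add atoms: N-phenylbis(trifluoromethanesulfonimide) O=S(=O)(N(c1ccccc1)S(=O)(=O)C(F)(F)F)C(F)(F)F
Why: E1cB cleavage of the N–H carbamate (the isocyanate is scavenged by Et2NH) frees the phenoxide, which is triflated in the same pot to give a 2-(trimethylsilyl)aryl triflate, the standard fluoride-triggered aryne precursor.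

Step 7
Reactants: 15 4′-hydroxyacetophenone
Product: 16 4′-(methoxymethoxy)acetophenone
Conditions: MOMCl, iPr2NEt, CH2Cl2, 0 °C to rt
Reagents that add atoms: chloromethyl methyl ether COCCl
Why: MOM protection of the phenol gives a group that is stable to base, hydride transfer and fluoride and leaves in the final step together with the C5 acetal.

Step 8
Reactants: 16 4′-(methoxymethoxy)acetophenone
Product: 17 methyl 3-[4-(methoxymethoxy)phenyl]-3-oxopropanoate
Conditions: NaH, (MeO)2CO, THF, reflux; AcOH quench
Reagents that add atoms: dimethyl carbonate COC(=O)OC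
Why: Crossed Claisen condensation of the ketone enolate with the non-enolisable carbonate is driven by formation of the stabilised β-keto ester enolate.

Step 9
Reactants: 17 methyl 3-[4-(methoxymethoxy)phenyl]-3-oxopropanoate
Product: 18 methyl (3S)-3-hydroxy-3-[4-(methoxymethoxy)phenyl]propanoate
Conditions: RuCl(p-cymene)[(S,S)-TsDPEN] (1 mol%), HCO2H/Et3N (5:2), DMF, 40 °C
Reagents that add atoms: none
Why: Noyori–Ikariya asymmetric transfer hydrogenation of the aryl ketone, in which the aryl group sits against the η6-arene of the (S,S)-catalyst so that hydride should reach the face giving the (S)-carbinol, by the same sense as for aryl methyl ketones.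

Step 10
Reactants: 18 methyl (3S)-3-hydroxy-3-[4-(methoxymethoxy)phenyl]propanoate
Product: 19 methyl (3S)-3-[4-(methoxymethoxy)phenyl]-3-(trimethylsilyloxy)propanoate
Conditions: TMSCl, imidazole, CH2Cl2, 0 °C; non-aqueous work-up
Reagents that add atoms: chlorotrimethylsilane C[Si](C)(C)Cl
Why: O-silylation stores the carbinol as a neutral, proton-free latent alkoxide that fluoride can release in the key step.

Step 11
Reactants: 14 4-methoxy-2-(methoxymethoxy)-3-(3-methylbut-2-en-1-yl)-6-(trimethylsilyl)phenyl trifluoromethanesulfonate; 19 methyl (3S)-3-[4-(methoxymethoxy)phenyl]-3-(trimethylsilyloxy)propanoate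
Product: 23 (2S)-7-methoxy-5-(methoxymethoxy)-2-[4-(methoxymethoxy)phenyl]-6-(3-methylbut-2-en-1-yl)-2,3-dihydro-4H-chromen-4-one, via cesium alkoxide 20 (not isolated), via aryne 21 (not isolated), via aryl cesium adduct 22 (not isolated)
Conditions: CsF, 18-crown-6, THF, 0 °C to rt; 14 and 19 (1.3 equiv) added together slowly
Reagents that add atoms: none
Why: Proposed new method: fluoride unmasks both partners at once, cleaving the O–Si bond of 19 to alkoxide 20 and the C–Si bond of 14 (with loss of triflate) to aryne 21; 20 adds to aryne carbon C8a, the aryl carbanion 22 so formed at C4a attacks the methyl ester, and the expelled methoxide is taken up by the silyl group of a further molecule of 19 as MeOSiMe3, so that free alkoxide should not build up. The closest known reaction type is the fluoride-induced annulation of arynes with salicylate esters to xanthones (phenoxide addition, then acyl capture of the aryl anion), extended here to an aliphatic β-silyloxy ester as latent alkoxide. Ring C closes by 6-exo-trig attack of the C4a carbanion on the ester carbon, after O1–C8a has been made intermolecularly. No new stereocentre is formed: C2 comes in with 19 and should keep its (S) configuration because neither its C–O nor its C–H bond is touched. The regioselectivity needed (oxygen at C8a, acyl at C4a) is secured by the C5 methoxymethoxy group, whose inductive pull stabilises negative charge at the adjacent C4a and distorts the aryne so that C8a is its electrophilic end, as for other 3-alkoxyarynes. The chemoselectivity needed (acyl capture of 22 before proton transfer) is served by the proton-free medium and the six-membered geometry of the closure.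

Step 12
Reactants: 23 (2S)-7-methoxy-5-(methoxymethoxy)-2-[4-(methoxymethoxy)phenyl]-6-(3-methylbut-2-en-1-yl)-2,3-dihydro-4H-chromen-4-one
Product: 24 (2S)-5-hydroxy-2-(4-hydroxyphenyl)-7-methoxy-6-(3-methylbut-2-en-1-yl)-2,3-dihydro-4H-chromen-4-one
Conditions: 3 M aq. HCl, MeOH, rt to 40 °C
Reagents that add atoms: none
Why: Acid-catalysed methanolysis of the two aryl methoxymethyl acetals (the peri C5 acetal is the more labile) should free both phenols under conditions mild enough to leave the prenyl alkene and the C2 stereocentre untouched.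

**Compound list**

1 | 3-methoxyphenol | COc1cccc(O)c1 | starting material
2 | 1-methoxy-3-(methoxymethoxy)benzene | COCOc1cccc(OC)c1 | intermediate
3 | 2-methoxy-6-(methoxymethoxy)phenyllithium | COCOc1cccc(OC)c1[Li] | intermediate
4 | 1-methoxy-3-(methoxymethoxy)-2-(3-methylbut-2-en-1-yl)benzene | COCOc1cccc(OC)c1CC=C(C)C | intermediate
5 | 4-methoxy-2-(methoxymethoxy)-3-(3-methylbut-2-en-1-yl)phenyllithium | COCOc1c([Li])ccc(OC)c1CC=C(C)C | intermediate
6 | dimethyl [4-methoxy-2-(methoxymethoxy)-3-(3-methylbut-2-en-1-yl)phenyl]boronate | COCOc1c(B(OC)OC)ccc(OC)c1CC=C(C)C | intermediate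
7 | 4-methoxy-2-(methoxymethoxy)-3-(3-methylbut-2-en-1-yl)phenol | COCOc1c(O)ccc(OC)c1CC=C(C)C | intermediate
8 | 4-methoxy-2-(methoxymethoxy)-3-(3-methylbut-2-en-1-yl)phenyl N-isopropylcarbamate | COCOc1c(OC(=O)NC(C)C)ccc(OC)c1CC=C(C)C | intermediate
9 | 4-methoxy-2-(methoxymethoxy)-3-(3-methylbut-2-en-1-yl)phenyl N-(tert-butyldimethylsilyl)-N-isopropylcarbamate | COCOc1c(OC(=O)N(C(C)C)[Si](C)(C)C(C)(C)C)ccc(OC)c1CC=C(C)C | intermediate
10 | 6-lithio derivative of 9 (lithium ortho to the carbamate oxygen) | COCOc1c(OC(=O)N(C(C)C)[Si](C)(C)C(C)(C)C)c([Li])cc(OC)c1CC=C(C)C | intermediate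
11 | 4-methoxy-2-(methoxymethoxy)-3-(3-methylbut-2-en-1-yl)-6-(trimethylsilyl)phenyl N-(tert-butyldimethylsilyl)-N-isopropylcarbamate | COCOc1c(OC(=O)N(C(C)C)[Si](C)(C)C(C)(C)C)c([Si](C)(C)C)cc(OC)c1CC=C(C)C | intermediate
12 | 4-methoxy-2-(methoxymethoxy)-3-(3-methylbut-2-en-1-yl)-6-(trimethylsilyl)phenyl N-isopropylcarbamate | COCOc1c(OC(=O)NC(C)C)c([Si](C)(C)C)cc(OC)c1CC=C(C)C | intermediate
13 | 4-methoxy-2-(methoxymethoxy)-3-(3-methylbut-2-en-1-yl)-6-(trimethylsilyl)phenol (present as its DBU salt) | COCOc1c(O)c([Si](C)(C)C)cc(OC)c1CC=C(C)C | intermediate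
14 | 4-methoxy-2-(methoxymethoxy)-3-(3-methylbut-2-en-1-yl)-6-(trimethylsilyl)phenyl trifluoromethanesulfonate | COCOc1c(OS(=O)(=O)C(F)(F)F)c([Si](C)(C)C)cc(OC)c1CC=C(C)C | intermediate
15 | 4′-hydroxyacetophenone | CC(=O)c1ccc(O)cc1 | starting material
16 | 4′-(methoxymethoxy)acetophenone | CC(=O)c1ccc(OCOC)cc1 | intermediate
17 | methyl 3-[4-(methoxymethoxy)phenyl]-3-oxopropanoate | COC(=O)CC(=O)c1ccc(OCOC)cc1 | intermediate
18 | methyl (3S)-3-hydroxy-3-[4-(methoxymethoxy)phenyl]propanoate | COC(=O)C[C@@H](c1ccc(OCOC)cc1)O | intermediate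
19 | methyl (3S)-3-[4-(methoxymethoxy)phenyl]-3-(trimethylsilyloxy)propanoate | COC(=O)C[C@@H](c1ccc(OCOC)cc1)O[Si](C)(C)C | intermediate
20 | cesium (1S)-3-methoxy-1-[4-(methoxymethoxy)phenyl]-3-oxopropan-1-olate | COC(=O)C[C@@H](c1ccc(OCOC)cc1)[O-].[Cs+] | intermediate
21 | 5-methoxy-3-(methoxymethoxy)-4-(3-methylbut-2-en-1-yl)benzyne (triple bond C4a≡C8a) | COCOC1=C(CC=C(C)C)C(OC)=CC#C1 | intermediate
22 | methyl (3S)-3-[2-cesio-5-methoxy-3-(methoxymethoxy)-4-(3-methylbut-2-en-1-yl)phenoxy]-3-[4-(methoxymethoxy)phenyl]propanoate | COC(=O)C[C@@H](c1ccc(OCOC)cc1)Oc1cc(OC)c(CC=C(C)C)c(OCOC)c1[Cs] | intermediate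
23 | (2S)-7-methoxy-5-(methoxymethoxy)-2-[4-(methoxymethoxy)phenyl]-6-(3-methylbut-2-en-1-yl)-2,3-dihydro-4H-chromen-4-one | COc1cc2c(c(OCOC)c1CC=C(C)C)C(=O)C[C@@H](c1ccc(OCOC)cc1)O2 | intermediate
24 | (2S)-5-hydroxy-2-(4-hydroxyphenyl)-7-methoxy-6-(3-methylbut-2-en-1-yl)-2,3-dihydro-4H-chromen-4-one | COc1cc2c(c(O)c1CC=C(C)C)C(=O)C[C@@H](c1ccc(O)cc1)O2 | target

**Step count and risks**

Total step count: 12. Longest linear sequence: 8 steps (steps 1 to 6, then 11 and 12).

Step 11 (carries the label Proposed new method). What may go wrong: retro-aldol cleavage or β-elimination of the alkoxide before it meets the aryne; proton capture by the aryl carbanion before acyl transfer, which would stop at the uncyclised aryl ether; base-induced opening of ring C to the chalcone with loss of configuration at C2. The fallback uses known chemistry, sets out from 14 and returns at 23. Treatment of 14 with acetic acid and CsF in THF at 125 °C (sealed tube) is the known insertion of an aryne into the C–O bond of a carboxylic acid, and should give 1-[6-hydroxy-4-methoxy-2-(methoxymethoxy)-3-(3-methylbut-2-en-1-yl)phenyl]ethanone F1 with the same regiochemistry. Condensation with N,N-dimethylformamide dimethyl acetal would give (E)-3-(dimethylamino)-1-[6-hydroxy-4-methoxy-2-(methoxymethoxy)-3-(3-methylbut-2-en-1-yl)phenyl]prop-2-en-1-one F2, which should close on brief warming in AcOH to 7-methoxy-5-(methoxymethoxy)-6-(3-methylbut-2-en-1-yl)-4H-chromen-4-one F3. Enantioselective conjugate addition of 4-(methoxymethoxy)phenylboronic acid (Pd(OCOCF3)2, the tert-butyl pyridine-oxazoline ligand of the enantiomer that delivers the 2S product, NH4PF6, H2O, 1,2-dichloroethane, 60 °C) would then give 23.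

Step 3. What may go wrong: deprotonation at the wrong site (ortho to the methoxy group or at the benzylic–allylic CH2), or over-oxidation of the electron-rich phenol during peroxide treatment. The fallback sets out from 4 and returns at aryne 21 in step 11. It replaces metalation by sterically controlled C–H borylation ([Ir(OMe)(cod)]2, 4,4′-di-tert-butyl-2,2′-bipyridine, B2pin2, THF, 60 °C) at the only ring C–H without an ortho substituent, giving 2-[3-methoxy-5-(methoxymethoxy)-4-(3-methylbut-2-en-1-yl)phenyl]-4,4,5,5-tetramethyl-1,3,2-dioxaborolane F4. Oxidation with NaBO3·4H2O would give 3-methoxy-5-(methoxymethoxy)-4-(3-methylbut-2-en-1-yl)phenol F5, and iPrNCO would give 3-methoxy-5-(methoxymethoxy)-4-(3-methylbut-2-en-1-yl)phenyl N-isopropylcarbamate F6. The operations of step 5 should then silylate between the carbamate and the methoxymethoxy group (the stronger co-director) to give 5-methoxy-3-(methoxymethoxy)-4-(3-methylbut-2-en-1-yl)-2-(trimethylsilyl)phenyl N-isopropylcarbamate F7, and those of step 6 would give 5-methoxy-3-(methoxymethoxy)-4-(3-methylbut-2-en-1-yl)-2-(trimethylsilyl)phenyl trifluoromethanesulfonate F8. This isomeric silyl triflate releases the same aryne 21 with fluoride.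

Step 12. What may go wrong: acid-induced cyclisation of the freed C5 phenol onto the prenyl double bond, or acid-catalysed opening of ring C with erosion of configuration at C2. The fallback sets out from 23 and returns at 24 without Brønsted acid. TESOTf and 2,2′-bipyridyl in CH2Cl2 at 0 °C should exchange both aryl methoxymethyl ethers for silyl ethers, giving (2S)-7-methoxy-6-(3-methylbut-2-en-1-yl)-5-(triethylsilyloxy)-2-[4-(triethylsilyloxy)phenyl]-2,3-dihydro-4H-chromen-4-one F9. Et3N·3HF in THF would then free both phenols to give 24.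

**Further compounds**

F1 | step 11 | 1-[6-hydroxy-4-methoxy-2-(methoxymethoxy)-3-(3-methylbut-2-en-1-yl)phenyl]ethanone | CC(=O)c1c(O)cc(OC)c(CC=C(C)C)c1OCOC
F2 | step 11 | (E)-3-(dimethylamino)-1-[6-hydroxy-4-methoxy-2-(methoxymethoxy)-3-(3-methylbut-2-en-1-yl)phenyl]prop-2-en-1-one | CN(C)/C=C/C(=O)c1c(O)cc(OC)c(CC=C(C)C)c1OCOC
F3 | step 11 | 7-methoxy-5-(methoxymethoxy)-6-(3-methylbut-2-en-1-yl)-4H-chromen-4-one | O=c1ccoc2cc(OC)c(CC=C(C)C)c(OCOC)c12
F4 | step 3 | 2-[3-methoxy-5-(methoxymethoxy)-4-(3-methylbut-2-en-1-yl)phenyl]-4,4,5,5-tetramethyl-1,3,2-dioxaborolane | COCOc1cc(B2OC(C)(C)C(C)(C)O2)cc(OC)c1CC=C(C)C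
F5 | step 3 | 3-methoxy-5-(methoxymethoxy)-4-(3-methylbut-2-en-1-yl)phenol | COCOc1cc(O)cc(OC)c1CC=C(C)C
F6 | step 3 | 3-methoxy-5-(methoxymethoxy)-4-(3-methylbut-2-en-1-yl)phenyl N-isopropylcarbamate | COCOc1cc(OC(=O)NC(C)C)cc(OC)c1CC=C(C)C
F7 | step 3 | 5-methoxy-3-(methoxymethoxy)-4-(3-methylbut-2-en-1-yl)-2-(trimethylsilyl)phenyl N-isopropylcarbamate | COCOc1c([Si](C)(C)C)c(OC(=O)NC(C)C)cc(OC)c1CC=C(C)C
F8 | step 3 | 5-methoxy-3-(methoxymethoxy)-4-(3-methylbut-2-en-1-yl)-2-(trimethylsilyl)phenyl trifluoromethanesulfonate | COCOc1c([Si](C)(C)C)c(OS(=O)(=O)C(F)(F)F)cc(OC)c1CC=C(C)C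
F9 | step 12 | (2S)-7-methoxy-6-(3-methylbut-2-en-1-yl)-5-(triethylsilyloxy)-2-[4-(triethylsilyloxy)phenyl]-2,3-dihydro-4H-chromen-4-one | COc1cc2c(c(O[Si](CC)(CC)CC)c1CC=C(C)C)C(=O)C[C@@H](c1ccc(O[Si](CC)(CC)CC)cc1)O2
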